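The target in this flask rises and then falls, and two rates draw that curve. The flask has the reagent charge of the maple and birch runs, with substrate between theirs.

| flask | substrate | reagent in the second phase | remark | time | volume of the second phase over the first |
|---|---|---|---|---|---|
| maple | 16 mM | 48 mM | run made earlier |  |  |
| birch | 36 mM | 48 mM | run made earlier |  |  |
| larch | 24 mM | 96 mM | run made earlier |  |  |
| flask | 24 mM | 48.0 mM |  | 30 min | 2.0 |

- maple (time / min: target / %, substrate / %): 2.50: 17, 83; 4.00: 28, 70; 6.00: 45, 55; 10.0: 67, 31; 20.0: 82, 4; 30.0: 84, 3
- birch (time / min: target / %, substrate / %): 2.50: 15, 87; 4.00: 25, 74; 6.00: 38, 58; 10.0: 57, 39; 20.0: 76, 20; 30.0: 77, 13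
- larch (time / min: target / %, substrate / %): 2.50: 27, 73; 5.00: 59, 39; 8.00: 78, 16; 15.0: 89, 5; 30.0: 83, 1

(scatter of a reading: 1.5 percentage points)

- in the second phase: reagent in the second phase; everything else is in the first
- charges count per volume of the first phase; a concentration in a rate is the amount of a species over the volume of its own phase; every rate counts per litre of the first phase
- candidate steps: target -> over-reaction product B; substrate + reagent in the reaction phase -> target; reagent in the reaction phase <-> reagent in the second phase; target -> over-reaction product A; 2 reagent in the reaction phase -> self-condensation product
- the earlier runs hold the two phases in the same ratio of volumes as the flask asked about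

- amount of target at 30 min, in percent of the substrate charged
- part of the substrate charged that has reacted at 30 min

1. My reckoning takes the transfer from the second phase as keeping pace, so c(reagent in the reaction phase) stays about level and substrate decays pseudo-first-order. From 2.50 min to 10.0 min, maple gives 0.131 min⁻¹ and birch 0.107 min⁻¹. The flask gets their mean, 0.119 min⁻¹.

2. Target therefore starts at about that rate, ignoring the slower first minutes, while c(substrate) halves every 5.82 min.

3. From 15.0 min to 30.0 min, larch loses 10 percentage points of target plus substrate, with target near 86.0%. That gives the target's loss rate, the share of target gone per minute: 0.00775 min⁻¹. Each of the four readings carries 1.5 points.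

4. Substrate decays faster than target. Gain equals loss when c(substrate)/c(target) equals the loss rate over the substrate rate, at ln(ratio of rates)/(difference of rates) = 24.5 min, with target at 82.7%.

5. The peak comes earlier than the reading, so the curve is falling gently by then, with a half-life of 89.4 min. At 30 min I reckon 81.8% target and 97.2% reacted.

The forecast gives 81.5% and 94%, a lower conversion than mine, and for its yield it reasons that “Target is lost slowly after forming”.

The flask gives 82.3% target and 95.1% reacted, with over-reaction product B at 12.7%.

    target → over-reaction product B (k = 0.00670 min⁻¹)
    substrate + reagent in the reaction phase → target (k = 10.0 L mol⁻¹ min⁻¹)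
    reagent in the reaction phase ⇌ reagent in the second phase, rate k3*([reagent in the reaction phase] - [reagent in the second phase]/K3) per volume of the first phase (partition coefficient = 0.470, kL = 0.160 min⁻¹)
    target → over-reaction product A (k = 5.40 × 10⁻⁵ min⁻¹)
    2 reagent in the reaction phase → self-condensation product (k = 1.30 L mol⁻¹ min⁻¹)

Target plus substrate in this flask at 30 min, run down at the loss rate 0.00775 min⁻¹ to 2.0 h, comes to 43.4%. The same flask read at 2.0 h holds 47.7% target.

The earlier runs and the new flask stem from a simulated flask from invented constants, noise included.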